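## Analysis of the target

The target is a cis-fused decalin of the nor-eremophilane type with fourteen skeletal carbons. Ring A (C5 to C10) carries a 2-acetyl enone (C6=C7, acetyl C11/C12 on C7, ketone C8), the angelate on C9 and a tertiary alcohol on C10. Ring B (C1 to C5, C10) carries the C3 acetate, the C4 methyl (C15) and the quaternary C5 with its methyl (C14). The five stereocentres are contiguous: C3 (S), C4 (R), C5 (R), C10 (R) and C9 (S). Taking the face of the C5 methyl as β, the C3 acetate, both methyls and the C10 hydroxyl are β and the C9 angelate is α, so the ring fusion is cis and the C9/C10 oxygens are trans. The sensitive points are: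

- the angelate, which drifts from Z to E under nucleophilic catalysis, iodine or radicals;
- the doubly activated C6=C7 alkene, a strong Michael acceptor that is isolable only because C5 is quaternary;
- the C8 ketone/C10 hydroxyl aldol pair (retro-aldol, dehydration);
- C9–H, which lies between a ketone and an ester and can epimerise.

The difficulty is the pair of adjacent fully substituted carbons C5 and C10, flanked by C4 and C9, together with five oxygen functions of four kinds on a small skeleton. The strategy rests on one feature: C4 and C5 are adjacent, each bears a methyl, the methyls are cis, and C5 sits next to the oxygenated C10. They are therefore the β- and α-carbons of a C10 enone, and the C3 oxygen is its γ-position, which is the substitution pattern of a quinone monoketal.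

## Retrosynthetic reasoning

Positions follow the numbering above; "decalin" names below use it as well.

**C7–C11.** The acetyl group is removed first, back to the vinyl iodide 28, to be joined by a Stille coupling with a masked acetyl nucleophile. The ene-dione is the most electrophilic part of the target, so it should appear in the last operation. C7 of a plain enone can be addressed without ambiguity by α-iodination.

**C9–O ester.** Iodide 28 is cut into the α-ketol 25 and angelic acid 26. The angelate is put on after the iodination, because iodine isomerises Z enoates, and before the ene-dione exists.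

**Functional group changes on ring A and C3.** Ketol 25 comes from the MOM ether 24, the iodide 24 from enone 23, and the acetate 23 from the hydroxy enone 22. The C3 acetate is introduced only once the C8 carbinol has been oxidised, so that the two secondary alcohols never have to be told apart by acylation.

**Enone from the metathesis alkene.** Enone 22 is traced to the allylic alcohol 21 and that to the epoxide 18 of the C7=C8 alkene 17. The alkene must move from C7=C8 to C6=C7 while oxygen arrives on C8. An epoxide opened by a selenium nucleophile at C7, followed by selenoxide elimination, does this. A strong amide base was avoided because it would have syn hydrogens on both C6 and C9 to choose from and three free hydroxyls to deprotonate.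

**C3 oxygen.** Alcohol 17 comes from ketone 16 and that from the dimethyl ketal 15. The ketal carries the C3 oxygen through the early steps without a stereocentre. The reduction is done on the bicycle, where the C4 and C5 methyls shield one face of C3.

**C7=C8 (ring A).** The bicycle 15 is opened by retro-metathesis to the diene 14. The allyl group on C5 supplies C6 and C7, so the partner on C10 must be a vinyl-bearing C9. Ring A then closes from two arms that are cis on adjacent carbons.

**C9–C10.** Diene 14 is cut into ketone 8 and the allyl MOM ether 11 (from allyl alcohol 9 and chloromethyl methyl ether 10). One C–C bond brings C8, C9 and the C9 oxygen, and sets C9 and C10 together. MOM was chosen because its allyl ether lithiates cleanly without rearrangement and because it is removed by a Lewis acid that the aldol unit tolerates.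

**C4–C15 and C5–C6 (key disconnection).** Ketone 8 is cut into enone 3, trimethylaluminium 4 and allyl iodide 5. Both methyl-bearing stereocentres and the quaternary carbon arise in one flask from an achiral enone. Ring B keeps all its carbons from the start.

**Enone 3.** It is traced to the quinone monoketal 2 and to the phenol 1 by selective hydrogenation and oxidative ketalisation. Two steps reach the key-step substrate.

## Alternatives that were turned down

**Alternative 1: enzymatic cyclisation.** The disconnection cuts C6–C7 and C5–C10 back to acyclic farnesyl diphosphate A1. In the forward step a magnesium-dependent terpene cyclase (aristolochene synthase) ionises A1 and closes both rings. A hydride shift to C4 and a methyl shift from C10 to C5 follow, giving (+)-aristolochene A2.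
- For: both rings and the C4/C5 cis-dimethyl pair, in the correct absolute sense, come in one step without protecting groups. On skeletal step economy and on control of C4/C5 this is stronger than the chosen route.
- Against: A2 is a hydrocarbon. The target needs oxygen at C3, C8, C9, C10 and C11, loss of one isopropenyl carbon, and the C6=C7 alkene. The C3 oxygen would have to be placed on an unactivated methylene with no directing handle. The C9=C10 alkene of A2 does not lead simply to the trans 9α,10β pattern. Enzyme supply and scale add a separate burden.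
- Comparison: the chosen route carries the C3 oxygen from phenol 1 and builds ring A with its oxygens already in place, so the post-skeleton oxidation work that dominates this alternative is avoided.

**Alternative 2: cyclopropanol homoenolate closure of ring B.** The disconnection cuts C1–C10 and leads to the cyclopropanol ketone A3. In the forward step a zinc or titanium alkoxide of A3 opens to a β-metallo ketone whose carbon C1 adds to the C10 ketone. This closes ring B and gives the hydroxy ketone A4.
- For: the C10 hydroxyl and the C3 ketone appear together and the fusion is cis by the intramolecular mode. On forming the C10 carbinol this is at least as direct as the chosen route.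
- Against: zinc homoenolates are weak nucleophiles and the C10 ketone is α-quaternary. A3 already needs the C4/C5 pair, with C4 on a side chain where its control is harder, so the central problem is moved, not solved. Ring A of A4 is saturated, so the C9 oxygen, the C6=C7 alkene and the acetyl group all remain to be introduced, C9 by enolate oxidation next to a quaternary carbon.
- Comparison: the chosen route sets C4/C5 in one catalytic step on the ring and brings the C9 oxygen in the same bond formation that makes C10.

**Alternative 3: silicon-tethered angular methyl.** The disconnection cuts C5–C14 and leads to the bromomethylsilyl ether A5. In the forward step a tin hydride radical chain turns the tether into an α-silyl radical. It adds 5-exo to C5, the β-carbon of the C4=C5 enone, and gives the oxasilolane A6.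
- For: the tether forces C14 cis to the C10 oxygen. That is stronger than the chosen route, where this relation depends on the facial selectivity of an intermolecular addition (step 5).
- Against: A5 needs the tertiary allylic C10 carbinol as a single enantiomer beforehand. C4 is set only by hydrogen-atom transfer or later equilibration. The C14–Si bond must be cleaved to C–H, whereas the easy cleavage mode of such silanes is oxidation to a carbinol. The tin reagent is stoichiometric, and ring A still needs all its oxidation.
- Comparison: the chosen route takes both methyls from cheap reagents with a known sense of relative control and needs no tether to install or remove.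

Key step: step 3

Assumption: the antipode of the phosphoramidite L* (O,O'-(1,1'-binaphthalene-2,2'-diyl) N,N-bis(1-phenylethyl)phosphoramidite) that delivers methyl to the Re face of the β-carbon of 3 is used; both antipodes are commercial and the sense of induction would be checked on 3 first.

## Route

Step 1
Reactants: 1 4-methoxy-2-methylphenol
Product: 2 4,4-dimethoxy-2-methylcyclohexa-2,5-dien-1-one
Conditions: PhI(OAc)2, MeOH, 0 °C to rt
Reagents that add atoms: methanol, CO
Why: Oxidative dearomatisation of a p-methoxyphenol by trivalent iodine; methanol captures the cationic intermediate at the methoxy-bearing para carbon and gives the quinone monoketal with the C3 oxygen masked.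

Step 2
Reactants: 2 4,4-dimethoxy-2-methylcyclohexa-2,5-dien-1-one
Product: 3 4,4-dimethoxy-2-methylcyclohex-2-en-1-one
Conditions: H2 (1 atm), RhCl(PPh3)3 (cat.), toluene, rt
Reagents that add atoms: none
Why: Homogeneous hydrogenation with RhCl(PPh3)3 discriminates by alkene substitution, so the disubstituted C1=C2 alkene of the cross-conjugated dienone is reduced and the methyl-bearing alkene stays; neutral conditions avoid loss of methanol and rearomatisation.

Step 3
Reactants: 3 4,4-dimethoxy-2-methylcyclohex-2-en-1-one; 4 trimethylaluminium; 5 allyl iodide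
Product: 8 (2R,3R)-4,4-dimethoxy-2,3-dimethyl-2-(prop-2-en-1-yl)cyclohexan-1-one, via dimethylaluminium enolate 6 (not isolated), via lithium aluminate enolate 7 (not isolated)
Conditions: Cu(OTf)2 (5 mol %), L* (10 mol %), AlMe3, Et2O, −30 °C; then MeLi, THF/HMPA, allyl iodide, −30 °C to rt
Reagents that add atoms: trimethylaluminium, C[Al](C)C; allyl iodide, C=CCI
Why: AlMe3 reduces Cu(OTf)2 to monovalent copper and transfers methyl to it; the phosphoramidite-bound methylcopper complexes the C4=C5 alkene of 3, whose carbonyl is activated by aluminium, adds at the β-carbon C4 through a transient trivalent copper species and reductively eliminates, which forms the C4–C15 bond and leaves the regiodefined enolate 6. MeLi turns 6 into the more nucleophilic aluminate 7, whose α-carbon C5 displaces iodide from allyl iodide (SN2) and forms the C5–C6 bond. The closest known reaction type is the copper/phosphoramidite-catalysed conjugate addition of trialkylaluminium reagents to 2-methylcyclohex-2-enones with allyl halide capture of the enolate; only the γ,γ-dimethoxy substitution is new. No ring is closed. C4 is set by the chiral copper catalyst (methyl to the Re face, R centre); C5 is set by the substrate, because allylic 1,2-strain with the C5 methyl turns the new C4 methyl pseudoaxial and the electrophile enters on the opposite face, so allyl is trans to it and the two methyls are cis (5R). The step needs 1,4- over 1,2-methyl transfer, secured by ether solvent and low temperature under which uncatalysed carbonyl addition of AlMe3 is slow, and alkylation at C5 and not C1, secured by the regiospecific enolate and a reactive allylic iodide that traps it before proton transfer. The ketal oxygens sit on the γ-carbon C3 of the enolate, so no β-elimination is open, and coordination of AlMe3 by Et2O tempers its Lewis acidity towards the ketal.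

Step 4
Reactants: 9 allyl alcohol; 10 chloromethyl methyl ether
Product: 11 3-(methoxymethoxy)prop-1-ene
Conditions: iPr2NEt, CH2Cl2, 0 °C to rt; distillation
Reagents that add atoms: chloromethyl methyl ether, COCCl
Why: O-alkylation of a primary alcohol by an α-chloro ether through its oxocarbenium ion, a standard MOM protection.

Step 5
Reactants: 8 (2R,3R)-4,4-dimethoxy-2,3-dimethyl-2-(prop-2-en-1-yl)cyclohexan-1-one; 11 3-(methoxymethoxy)prop-1-ene
Product: 14 (1R,2R,3R)-4,4-dimethoxy-1-[(1R)-1-(methoxymethoxy)prop-2-en-1-yl]-2,3-dimethyl-2-(prop-2-en-1-yl)cyclohexan-1-ol, via lithiated allyl ether 12 (not isolated), via alkoxyallylaluminium reagent 13 (not isolated)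
Conditions: 11, sBuLi, THF, −78 °C; Et2AlCl, −78 °C; then 8, −78 to −20 °C; aq. Rochelle salt
Reagents that add atoms: 3-(methoxymethoxy)prop-1-ene, C=CCOCOC
Why: γ-Alkoxyallylation of a ketone: deprotonation of 11 gives the oxygen-chelated Z allyl anion 12, and after transmetallation aluminium sits on the terminal carbon so that 13 adds through its oxygen-bearing carbon in a six-membered Zimmerman–Traxler chair and forms C9–C10. The reagent enters the C10 carbonyl on the α face, opposite the C5 and C4 methyls, which gives the 10β-hydroxyl. With the quaternary C5 pseudoequatorial and the Z alkoxy group pseudoaxial in the chair, C9 forms with its oxygen syn to the C10 oxygen in the open chain, which is the trans 9α,10β pattern after ring closure.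

Step 6
Reactants: 14 (1R,2R,3R)-4,4-dimethoxy-1-[(1R)-1-(methoxymethoxy)prop-2-en-1-yl]-2,3-dimethyl-2-(prop-2-en-1-yl)cyclohexan-1-ol
Product: 15 3,3-dimethoxy-9α-(methoxymethoxy)-4β,5β-dimethyl-cis-decal-7-en-10β-ol
Conditions: second-generation Grubbs catalyst RuCl2(=CHPh)(H2IMes)(PCy3) (5 mol %), CH2Cl2, 40 °C
Reagents that add atoms: none
Why: Ring-closing metathesis of two terminal alkenes held cis on adjacent carbons closes the six-membered ring A at C7=C8 with loss of ethylene; the ruthenium carbene tolerates the tertiary alcohol, the MOM ether and the ketal.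

Step 7
Reactants: 15 3,3-dimethoxy-9α-(methoxymethoxy)-4β,5β-dimethyl-cis-decal-7-en-10β-ol
Product: 16 10β-hydroxy-9α-(methoxymethoxy)-4β,5β-dimethyl-cis-decal-7-en-3-one
Conditions: PPTS, acetone/H2O, rt
Reagents that add atoms: water, O
Why: Acid-catalysed hydrolysis of a dimethyl ketal is far faster than that of a MOM ether, so only the C3 ketone is unmasked; the C10 alcohol is γ to the new ketone and cannot eliminate.

Step 8
Reactants: 16 10β-hydroxy-9α-(methoxymethoxy)-4β,5β-dimethyl-cis-decal-7-en-3-one
Product: 17 9α-(methoxymethoxy)-4β,5β-dimethyl-cis-decal-7-ene-3β,10β-diol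
Conditions: LiBH(sBu)3, THF, −78 °C; then NaOH, H2O2, 0 °C
Reagents that add atoms: none
Why: Ketone reduction by a bulky trialkylborohydride; the β face of C3 is shielded by the adjacent C4 methyl and the syn-axial C5 methyl, so hydride enters from the α face and gives the axial 3β-alcohol cis to the C4 methyl (3S).

Step 9
Reactants: 17 9α-(methoxymethoxy)-4β,5β-dimethyl-cis-decal-7-ene-3β,10β-diol
Product: 18 7β,8β-epoxy-9α-(methoxymethoxy)-4β,5β-dimethyl-cis-decalin-3β,10β-diol
Conditions: mCPBA, NaHCO3, CH2Cl2, 0 °C
Reagents that add atoms: mCPBA, OOC(=O)c1cccc(Cl)c1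
Why: Prilezhaev epoxidation of the only alkene; the homoallylic C10 hydroxyl and the shielding of the α face by the C9 MOM ether should favour the β epoxide, and the α epoxide would converge at 22 because C7 and C8 end as sp2 carbons.

Step 10
Reactants: 18 7β,8β-epoxy-9α-(methoxymethoxy)-4β,5β-dimethyl-cis-decalin-3β,10β-diol
Product: 21 9α-(methoxymethoxy)-4β,5β-dimethyl-cis-decal-6-ene-3β,8β,10β-triol, via hydroxy selenide 19 (not isolated), via selenoxide 20 (not isolated)
Conditions: (PhSe)2, NaBH4, EtOH, 78 °C; then THF, H2O2 (30 %), pyridine, 0 °C to rt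
Reagents that add atoms: none
Why: Epoxide-to-allylic-alcohol transposition via a selenide: phenylselenolate opens the epoxide by SN2 at C7, the carbon remote from the electron-withdrawing C9 oxygen, and syn elimination of the selenoxide runs away from the carbinol carbon towards C6. This gives C6=C7 and leaves the oxygen on C8.

Step 11
Reactants: 21 9α-(methoxymethoxy)-4β,5β-dimethyl-cis-decal-6-ene-3β,8β,10β-triol
Product: 22 3β,10β-dihydroxy-9α-(methoxymethoxy)-4β,5β-dimethyl-cis-decal-6-en-8-one
Conditions: MnO2 (activated, excess), CH2Cl2, rt
Reagents that add atoms: none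
Why: MnO2 oxidises allylic alcohols selectively, so the C8 carbinol becomes the enone while the saturated C3 alcohol and the tertiary C10 alcohol stay.

Step 12
Reactants: 22 3β,10β-dihydroxy-9α-(methoxymethoxy)-4β,5β-dimethyl-cis-decal-6-en-8-one
Product: 23 3β-acetoxy-10β-hydroxy-9α-(methoxymethoxy)-4β,5β-dimethyl-cis-decal-6-en-8-one
Conditions: Ac2O, pyridine, DMAP (cat.), CH2Cl2, 0 °C to rt
Reagents that add atoms: acetic anhydride, CC(=O)OC(C)=O
Why: DMAP-catalysed acylation of the only free secondary alcohol; the tertiary C10 alcohol does not react under these conditions and the C9 oxygen is still protected.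

Step 13
Reactants: 23 3β-acetoxy-10β-hydroxy-9α-(methoxymethoxy)-4β,5β-dimethyl-cis-decal-6-en-8-one
Product: 24 3β-acetoxy-10β-hydroxy-7-iodo-9α-(methoxymethoxy)-4β,5β-dimethyl-cis-decal-6-en-8-one
Conditions: I2, pyridine, CH2Cl2, rt
Reagents that add atoms: iodine, II
Why: α-Iodination of an enone by reversible pyridine addition at C6, iodination of the enolate at C7 and elimination, a sequence that works with a quaternary γ-carbon; it is placed before the angelate is present because iodine isomerises Z enoates.

Step 14
Reactants: 24 3β-acetoxy-10β-hydroxy-7-iodo-9α-(methoxymethoxy)-4β,5β-dimethyl-cis-decal-6-en-8-one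
Product: 25 3β-acetoxy-9α,10β-dihydroxy-7-iodo-4β,5β-dimethyl-cis-decal-6-en-8-one
Conditions: Me2BBr, CH2Cl2, −78 °C; then aq. NaHCO3, THF
Reagents that add atoms: none
Why: Lewis acid cleavage of a MOM ether: boron activates the acetal, bromide attacks its carbon and the bromomethyl ether is hydrolysed on work-up; at −78 °C the acetate, the vinyl iodide and the aldol unit should tolerate it.

Step 15
Reactants: 25 3β-acetoxy-9α,10β-dihydroxy-7-iodo-4β,5β-dimethyl-cis-decal-6-en-8-one; 26 angelic acid
Product: 28 3β-acetoxy-9α-angeloyloxy-10β-hydroxy-7-iodo-4β,5β-dimethyl-cis-decal-6-en-8-one, via mixed anhydride 27 (not isolated)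
Conditions: 26, 2,4,6-trichlorobenzoyl chloride, Et3N, toluene, rt; then 25, 75 °C
Reagents that add atoms: angelic acid, C/C=C(/C)C(=O)O
Why: Yamaguchi-type esterification: angelic acid is activated as the mixed anhydride 27 and transferred to the secondary α-ketol hydroxyl without a nucleophilic catalyst, conditions under which the Z geometry is kept; the tertiary C10 hydroxyl is too hindered to compete.

Step 16
Reactants: 28 3β-acetoxy-9α-angeloyloxy-10β-hydroxy-7-iodo-4β,5β-dimethyl-cis-decal-6-en-8-one
Product: 30 CNP0196241.1, 3β-acetoxy-7-acetyl-9α-angeloyloxy-10β-hydroxy-4β,5β-dimethyl-cis-decal-6-en-8-one (3S,4R,5R,9S,10R), via ethoxyvinyl dienone 29 (not isolated)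
Conditions: CH2=C(OEt)SnBu3, PdCl2(PhCN)2 (cat.), AsPh3, CuI, NMP, 40 °C; then HCl (1 M), THF, 0 °C
Reagents that add atoms: tributyl(1-ethoxyvinyl)stannane, CCCC[Sn](CCCC)(CCCC)C(=C)OCC; water, O
Why: Stille coupling of an α-iodoenone: zerovalent palladium inserts into C7–I, CuI assists transmetallation and reductive elimination forms C7–C11; mild aqueous acid then hydrolyses the enol ether 29 to the methyl ketone. The electrophilic ene-dione therefore appears only in the last operation.

## Compound list

1 | 4-methoxy-2-methylphenol | COc1ccc(O)c(C)c1 | starting material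
2 | 4,4-dimethoxy-2-methylcyclohexa-2,5-dien-1-one | CC1=CC(OC)(OC)C=CC1=O | intermediate
3 | 4,4-dimethoxy-2-methylcyclohex-2-en-1-one | CC1=CC(OC)(OC)CCC1=O | intermediate
4 | trimethylaluminium | C[Al](C)C | starting material
5 | allyl iodide | C=CCI | starting material
6 | dimethylaluminium (3R)-4,4-dimethoxy-2,3-dimethylcyclohex-1-en-1-olate | C[C@@H]1C(C)=C(O[Al](C)C)CCC1(OC)OC | intermediate
7 | lithium trimethyl[(3R)-4,4-dimethoxy-2,3-dimethylcyclohex-1-en-1-olato]aluminate | [Li+].C[C@@H]1C(C)=C(O[Al-](C)(C)C)CCC1(OC)OC | intermediate
8 | (2R,3R)-4,4-dimethoxy-2,3-dimethyl-2-(prop-2-en-1-yl)cyclohexan-1-one | C=CC[C@]1(C)[C@@H](C)C(OC)(OC)CCC1=O | intermediate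
9 | allyl alcohol | C=CCO | starting material
10 | chloromethyl methyl ether | COCCl | starting material
11 | 3-(methoxymethoxy)prop-1-ene | C=CCOCOC | intermediate
12 | [(Z)-3-(methoxymethoxy)prop-2-en-1-yl]lithium | [Li]C/C=C\OCOC | intermediate
13 | diethyl[(Z)-3-(methoxymethoxy)prop-2-en-1-yl]aluminium | CC[Al](CC)C/C=C\OCOC | intermediate
14 | (1R,2R,3R)-4,4-dimethoxy-1-[(1R)-1-(methoxymethoxy)prop-2-en-1-yl]-2,3-dimethyl-2-(prop-2-en-1-yl)cyclohexan-1-ol | C=CC[C@]1(C)[C@@H](C)C(OC)(OC)CC[C@]1(O)[C@H](OCOC)C=C | intermediate
15 | 3,3-dimethoxy-9α-(methoxymethoxy)-4β,5β-dimethyl-cis-decal-7-en-10β-ol | COCO[C@@H]1C=CC[C@]2(C)[C@@H](C)C(OC)(OC)CC[C@]12O | intermediate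
16 | 10β-hydroxy-9α-(methoxymethoxy)-4β,5β-dimethyl-cis-decal-7-en-3-one | COCO[C@@H]1C=CC[C@]2(C)[C@@H](C)C(=O)CC[C@]12O | intermediate
17 | 9α-(methoxymethoxy)-4β,5β-dimethyl-cis-decal-7-ene-3β,10β-diol | COCO[C@@H]1C=CC[C@]2(C)[C@@H](C)[C@@H](O)CC[C@]12O | intermediate
18 | 7β,8β-epoxy-9α-(methoxymethoxy)-4β,5β-dimethyl-cis-decalin-3β,10β-diol | COCO[C@@H]1[C@H]3O[C@H]3C[C@]2(C)[C@@H](C)[C@@H](O)CC[C@]12O | intermediate
19 | 9α-(methoxymethoxy)-4β,5β-dimethyl-7α-(phenylselanyl)-cis-decalin-3β,8β,10β-triol | COCO[C@@H]1[C@@H](O)[C@H]([Se]c3ccccc3)C[C@]2(C)[C@@H](C)[C@@H](O)CC[C@]12O | intermediate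
20 | selenoxide of 19 (7α-phenylseleninyl) | COCO[C@@H]1[C@@H](O)[C@H]([Se](=O)c3ccccc3)C[C@]2(C)[C@@H](C)[C@@H](O)CC[C@]12O | intermediate
21 | 9α-(methoxymethoxy)-4β,5β-dimethyl-cis-decal-6-ene-3β,8β,10β-triol | COCO[C@@H]1[C@@H](O)C=C[C@]2(C)[C@@H](C)[C@@H](O)CC[C@]12O | intermediate
22 | 3β,10β-dihydroxy-9α-(methoxymethoxy)-4β,5β-dimethyl-cis-decal-6-en-8-one | COCO[C@@H]1C(=O)C=C[C@]2(C)[C@@H](C)[C@@H](O)CC[C@]12O | intermediate
23 | 3β-acetoxy-10β-hydroxy-9α-(methoxymethoxy)-4β,5β-dimethyl-cis-decal-6-en-8-one | COCO[C@@H]1C(=O)C=C[C@]2(C)[C@@H](C)[C@@H](OC(C)=O)CC[C@]12O | intermediate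
24 | 3β-acetoxy-10β-hydroxy-7-iodo-9α-(methoxymethoxy)-4β,5β-dimethyl-cis-decal-6-en-8-one | COCO[C@@H]1C(=O)C(I)=C[C@]2(C)[C@@H](C)[C@@H](OC(C)=O)CC[C@]12O | intermediate
25 | 3β-acetoxy-9α,10β-dihydroxy-7-iodo-4β,5β-dimethyl-cis-decal-6-en-8-one | O[C@@H]1C(=O)C(I)=C[C@]2(C)[C@@H](C)[C@@H](OC(C)=O)CC[C@]12O | intermediate
26 | angelic acid, (Z)-2-methylbut-2-enoic acid | C/C=C(/C)C(=O)O | starting material
27 | angelic 2,4,6-trichlorobenzoic anhydride | C/C=C(/C)C(=O)OC(=O)c1c(Cl)cc(Cl)cc1Cl | intermediate
28 | 3β-acetoxy-9α-angeloyloxy-10β-hydroxy-7-iodo-4β,5β-dimethyl-cis-decal-6-en-8-one | C/C=C(/C)C(=O)O[C@@H]1C(=O)C(I)=C[C@]2(C)[C@@H](C)[C@@H](OC(C)=O)CC[C@]12O | intermediate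
29 | 3β-acetoxy-9α-angeloyloxy-7-(1-ethoxyvinyl)-10β-hydroxy-4β,5β-dimethyl-cis-decal-6-en-8-one | C/C=C(/C)C(=O)O[C@@H]1C(=O)C(C(=C)OCC)=C[C@]2(C)[C@@H](C)[C@@H](OC(C)=O)CC[C@]12O | intermediate
30 | CNP0196241.1, 3β-acetoxy-7-acetyl-9α-angeloyloxy-10β-hydroxy-4β,5β-dimethyl-cis-decal-6-en-8-one (3S,4R,5R,9S,10R) | C/C=C(/C)C(=O)O[C@@H]1C(=O)C(C(C)=O)=C[C@]2(C)[C@@H](C)[C@@H](OC(C)=O)CC[C@]12O | target

## Step count and least certain steps

Total: 16 steps. Longest linear sequence: 15 steps (steps 1 to 3 and 5 to 16); step 4 is a one-step side branch.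

**Step 3 (key step).** The β-carbon C4 lies between the ketal carbon and the methyl-bearing C5. The likely failures are slow or poorly enantioselective methyl transfer by the bulky chiral copper species, ionisation of the ketal by the Lewis acidic AlMe3, or sluggish alkylation of the aluminate with proton transfer to the C1 enolate. Fallback, from 3 back to 8: conjugate addition with Me2CuLi and TMSCl gives the racemic [(4,4-dimethoxy-2,3-dimethylcyclohex-1-en-1-yl)oxy]trimethylsilane F1. MeLi then regenerates the lithium enolate, which is allylated with allyl iodide 5 with the same trans preference. The racemate is separated by preparative chromatography on a chiral stationary phase into 8 and its enantiomer (2S,3S)-4,4-dimethoxy-2,3-dimethyl-2-(prop-2-en-1-yl)cyclohexan-1-one F2, which is discarded. This replaces asymmetric catalysis by resolution and costs half the material.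

**Step 5.** The reagent may add through its other allyl terminus, may enolise the hindered ketone, or may pass through the chair with C5 pseudoaxial and give the C9 epimer. Fallback, from 8 to 16, separating the C–C bond formation from the setting of C9:
- 1-lithio-1-methoxyallene (from methoxyallene and nBuLi) adds to C10 on the α face and gives the methoxyallene adduct F3.
- Dilute aqueous acid hydrolyses the enol ether and the ketal to the hydroxy vinyl ketone F4.
- Ring-closing metathesis with the second-generation Grubbs catalyst gives the 10β-hydroxy-7-ene-3,9-dione F5.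
- Me4NBH(OAc)3 binds the C10 hydroxyl and delivers hydride to the β face of C9, giving the trans diol 9α,10β-dihydroxy-7-en-3-one F6; this reagent leaves the remote C3 ketone alone.
- MOMCl 10 with iPr2NEt protects the secondary hydroxyl and gives 16.

**Step 8.** If ring B reacts through the chair with the C4 methyl axial, hydride may enter from the β face and the facial selectivity would fall or invert. Fallback, from 16 to 17: the 3α-alcohol F7 (the 3-epimer of 17) is inverted by a Mitsunobu reaction with 4-nitrobenzoic acid, PPh3 and DIAD to the 3β-(4-nitrobenzoate) F8. Methanolysis with K2CO3 in MeOH then gives 17.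

**Step 10.** Selenolate may open the epoxide at C8 instead of C7, which would end in the C7-oxygenated isomer. Fallback, from 17 to 23, with regiocontrol by hydroboration instead of epoxide opening:
- Acetylation of 17 gives the 3β-acetate F9.
- BH3·THF followed by NaBO3 places boron on C8, next to and anti to the C9 oxygen, and gives the 8β-alcohol F10.
- Dess–Martin periodinane gives the 8-ketone F11.
- IBX in DMSO at 70 °C dehydrogenates F11 to 23; only C6=C7 can form because C10 has no hydrogen.

**Step 15.** Acylation of a hindered α-ketol may be slow. Forcing it invites Z to E drift of the angelate, epimerisation at C9 or retro-aldol opening of ring A. Fallback, from 25 to 28: 25 is acylated with 2-[bis(2,2,2-trifluoroethoxy)phosphoryl]propanoic acid (DIC, cat. DMAP) to the phosphonopropanoate F12. A Still–Gennari olefination with acetaldehyde (KHMDS, 18-crown-6, THF, −78 °C) then builds the Z alkene on the ester and gives 28.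

**Step 16.** Transmetallation at the hindered C7 may be slow and lead to protodeiodination, and the ene-dione may decompose during hydrolysis. Fallback, from 28 to 30: a Nozaki–Hiyama–Kishi coupling with acetaldehyde (CrCl2, NiCl2 cat., DMF; divalent chromium, selective for aldehydes over ketones) gives the 7-(1-hydroxyethyl) enone F13 as a mixture of carbinol epimers. Dess–Martin periodinane oxidises F13 to 30 under neutral conditions.

## Further compounds

F1 | step 3 | racemic [(4,4-dimethoxy-2,3-dimethylcyclohex-1-en-1-yl)oxy]trimethylsilane | CC1C(C)=C(O[Si](C)(C)C)CCC1(OC)OC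
F2 | step 3 | (2S,3S)-4,4-dimethoxy-2,3-dimethyl-2-(prop-2-en-1-yl)cyclohexan-1-one | C=CC[C@@]1(C)[C@H](C)C(OC)(OC)CCC1=O
F3 | step 5 | (1R,2R,3R)-4,4-dimethoxy-1-(1-methoxypropa-1,2-dien-1-yl)-2,3-dimethyl-2-(prop-2-en-1-yl)cyclohexan-1-ol | C=CC[C@]1(C)[C@@H](C)C(OC)(OC)CC[C@]1(O)C(OC)=C=C
F4 | step 5 | (2R,3R,4R)-4-hydroxy-2,3-dimethyl-3-(prop-2-en-1-yl)-4-(prop-2-enoyl)cyclohexan-1-one | C=CC[C@]1(C)[C@@H](C)C(=O)CC[C@]1(O)C(=O)C=C
F5 | step 5 | 10β-hydroxy-4β,5β-dimethyl-cis-decal-7-ene-3,9-dione | O=C1C=CC[C@]2(C)[C@@H](C)C(=O)CC[C@]12O
F6 | step 5 | 9α,10β-dihydroxy-4β,5β-dimethyl-cis-decal-7-en-3-one | O[C@@H]1C=CC[C@]2(C)[C@@H](C)C(=O)CC[C@]12O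
F7 | step 8 | 9α-(methoxymethoxy)-4β,5β-dimethyl-cis-decal-7-ene-3α,10β-diol | COCO[C@@H]1C=CC[C@]2(C)[C@@H](C)[C@H](O)CC[C@]12O
F8 | step 8 | 10β-hydroxy-9α-(methoxymethoxy)-4β,5β-dimethyl-cis-decal-7-en-3β-yl 4-nitrobenzoate | COCO[C@@H]1C=CC[C@]2(C)[C@@H](C)[C@@H](OC(=O)c3ccc(cc3)[N+](=O)[O-])CC[C@]12O
F9 | step 10 | 10β-hydroxy-9α-(methoxymethoxy)-4β,5β-dimethyl-cis-decal-7-en-3β-yl acetate | COCO[C@@H]1C=CC[C@]2(C)[C@@H](C)[C@@H](OC(C)=O)CC[C@]12O
F10 | step 10 | 8β,10β-dihydroxy-9α-(methoxymethoxy)-4β,5β-dimethyl-cis-decalin-3β-yl acetate | COCO[C@@H]1[C@@H](O)CC[C@]2(C)[C@@H](C)[C@@H](OC(C)=O)CC[C@]12O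
F11 | step 10 | 10β-hydroxy-9α-(methoxymethoxy)-4β,5β-dimethyl-8-oxo-cis-decalin-3β-yl acetate | COCO[C@@H]1C(=O)CC[C@]2(C)[C@@H](C)[C@@H](OC(C)=O)CC[C@]12O
F12 | step 15 | 3β-acetoxy-10β-hydroxy-7-iodo-4β,5β-dimethyl-8-oxo-cis-decal-6-en-9α-yl 2-[bis(2,2,2-trifluoroethoxy)phosphoryl]propanoate | CC(C(=O)O[C@@H]1C(=O)C(I)=C[C@]2(C)[C@@H](C)[C@@H](OC(C)=O)CC[C@]12O)P(=O)(OCC(F)(F)F)OCC(F)(F)F
F13 | step 16 | 3β-acetoxy-9α-angeloyloxy-10β-hydroxy-7-(1-hydroxyethyl)-4β,5β-dimethyl-cis-decal-6-en-8-one (carbinol epimers) | C/C=C(/C)C(=O)O[C@@H]1C(=O)C(C(C)O)=C[C@]2(C)[C@@H](C)[C@@H](OC(C)=O)CC[C@]12O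
A1 | alternative 1 | (2E,6E)-farnesyl diphosphate | CC(C)=CCC/C(C)=C/CC/C(C)=C/COP(=O)(O)OP(=O)(O)O
A2 | alternative 1 | (+)-aristolochene | CC(=C)[C@H]1CC=C2CCC[C@H](C)[C@@]2(C)C1
A3 | alternative 2 | cyclopropanol ketone with C8 dioxolane, C10 ketone and 1-hydroxycyclopropyl on C4 | O=C1CC2(OCCO2)CC[C@]1(C)[C@@H](C)C1(O)CC1
A4 | alternative 2 | cis-fused 10β-hydroxy-4β,5β-dimethyl 3-ketone with C8 dioxolane | C1C3(OCCO3)CC[C@]2(C)[C@@H](C)C(=O)CC[C@]12O
A5 | alternative 3 | C4=C5 enone with C10 (bromomethyl)dimethylsilyl ether and C8 silyl ether | C1[C@@H](O[Si](C)(C)C(C)(C)C)CCC2=C(C)C(=O)CC[C@]12O[Si](C)(C)CBr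
A6 | alternative 3 | cis-fused oxasilolane (C10–O–SiMe2–C14–C5) with C3 ketone and C4 methyl | C1[C@@H](O[Si](C)(C)C(C)(C)C)CC[C@]2(C[Si](C)(C)O3)[C@@H](C)C(=O)CC[C@]123
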